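Ring B of the phenalenone (C3a, C4, C5, C6, C6a, C9b) is cut at C3a–C4 and C5–C6. Because the C5–C6 edge also belongs to the indane ring, both rings fall back to one tethered cycloaddition. In a single acid-mediated operation a tetralol aryl ketone closes to a lactol, dehydrates to an isobenzofuran, adds across a vinyl group held three atoms away and loses the oxygen bridge as water. The precursor is 5-methoxy-1-tetralol bearing at C8 a ketone whose alpha carbon is the naphthalene-1,8-diol ketal carbon, itself bonded to C5 of (4R,5S)-4-hydroxy-4-vinylcyclopent-2-enone; both stereocentres derive from (R)-4-silyloxycyclopentenone.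

Key step: step 13

Remark: the tetralin carbinol carbon is left uncontrolled because it becomes aromatic in step 13 (2–4 and 8–11 racemic, 19–23 epimeric at that carbon only); hydroxy ketone 20 equilibrates with its lactol 21; core atoms are numbered as in 1H-phenalen-1-one.

Step 1
Reactants: 1 5-methoxy-1-tetralone
Product: 2 5-methoxy-1,2,3,4-tetrahydronaphthalen-1-ol (racemic)
Conditions: NaBH4, MeOH, 0 °C
Reagents that add atoms: none
Why: Borohydride reduction of an aryl ketone; the new carbinol centre forms as a racemate, which is acceptable because this carbon is aromatised in step 13.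

Step 2
Reactants: 2 5-methoxy-1,2,3,4-tetrahydronaphthalen-1-ol
Product: 3 tert-butyl[(5-methoxy-1,2,3,4-tetrahydronaphthalen-1-yl)oxy]dimethylsilane (racemic)
Conditions: TBSCl, imidazole, DMF, rt
Reagents that add atoms: tert-butyldimethylsilyl chloride, CC(C)(C)[Si](C)(C)Cl
Why: Standard silyl ether formation on a secondary benzylic alcohol, giving a group that tolerates organolithium, enolate and silver-salt chemistry and leaves with fluoride.

Step 3
Reactants: 3 tert-butyl[(5-methoxy-1,2,3,4-tetrahydronaphthalen-1-yl)oxy]dimethylsilane
Product: 4 [(8-bromo-5-methoxy-1,2,3,4-tetrahydronaphthalen-1-yl)oxy](tert-butyl)dimethylsilane (racemic)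
Conditions: NBS, MeCN, 0 °C → rt, dark
Reagents that add atoms: N-bromosuccinimide, O=C1CCC(=O)N1Br
Why: Electrophilic aromatic bromination of an anisole in acetonitrile goes para to the methoxy group, which here is C8; exclusion of light suppresses benzylic radical bromination.

Step 4
Reactants: 5 naphthalene-1,8-diol; 6 ethyl dibromoacetate
Product: 7 ethyl naphtho[1,8-de][1,3]dioxine-2-carboxylate
Conditions: K2CO3, DMF, 70 °C, argon
Reagents that add atoms: none
Why: Double Williamson-type O-alkylation of the peri-diol by a gem-dihalide closes the six-membered dioxine, as in the formation of 1,3-benzodioxole-2-carboxylates from catechol and dihaloacetates.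

Step 5
Reactants: 4 [(8-bromo-5-methoxy-1,2,3,4-tetrahydronaphthalen-1-yl)oxy](tert-butyl)dimethylsilane; 7 ethyl naphtho[1,8-de][1,3]dioxine-2-carboxylate
Product: 9 [8-(tert-butyldimethylsilyloxy)-4-methoxy-5,6,7,8-tetrahydronaphthalen-1-yl](naphtho[1,8-de][1,3]dioxin-2-yl)methanone, via aryllithium 8 (not isolated)
Conditions: n-BuLi, THF, −78 °C; then added to 7 (1.3 equiv), THF, −78 °C; sat. aq NH4Cl
Reagents that add atoms: none
Why: Bromine–lithium exchange followed by acylation of the aryllithium with an alpha,alpha-dioxy ester, the established way from dialkoxyacetates to arylglyoxal acetals; the cold tetrahedral adduct and subsequent enolate formation should prevent a second addition.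

Step 6
Reactants: 9 [8-(tert-butyldimethylsilyloxy)-4-methoxy-5,6,7,8-tetrahydronaphthalen-1-yl](naphtho[1,8-de][1,3]dioxin-2-yl)methanone
Product: 11 [8-(tert-butyldimethylsilyloxy)-4-methoxy-5,6,7,8-tetrahydronaphthalen-1-yl](2-chloronaphtho[1,8-de][1,3]dioxin-2-yl)methanone, via lithium enolate 10 (not isolated)
Conditions: LiN(SiMe3)2, THF, −78 °C; then NCS, −78 °C; sat. aq NH4Cl; used crude
Reagents that add atoms: N-chlorosuccinimide, O=C1CCC(=O)N1Cl
Why: Enolate alpha-halogenation: the CH flanked by the ketone and two aryloxy groups is acidic, and its lithium enolate should be chlorinated at carbon far faster than either electron-rich arene reacts.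

Step 7
Reactants: 12 (R)-4-(tert-butyldimethylsilyloxy)cyclopent-2-en-1-one; 13 vinylmagnesium bromide
Product: 14 (1R,4R)-4-(tert-butyldimethylsilyloxy)-1-vinylcyclopent-2-en-1-ol
Conditions: CeCl3, THF, −78 °C; sat. aq NH4Cl
Reagents that add atoms: none
Why: Organocerium 1,2-addition to the enone, in which CeCl3 suppresses enolisation and conjugate addition; the vinyl group enters the carbonyl face anti to the C4 silyloxy group, setting the tertiary carbinol as R with OH cis to the silyl ether.

Step 8
Reactants: 14 (1R,4R)-4-(tert-butyldimethylsilyloxy)-1-vinylcyclopent-2-en-1-ol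
Product: 15 (1R,4R)-1-vinylcyclopent-2-ene-1,4-diol
Conditions: Bu4NF, THF, 0 °C → rt; aq NH4Cl
Reagents that add atoms: none
Why: Fluoride-mediated silyl ether cleavage under non-acidic conditions, which keeps the doubly allylic tertiary alcohol from ionising.

Step 9
Reactants: 15 (1R,4R)-1-vinylcyclopent-2-ene-1,4-diol
Product: 16 (R)-4-hydroxy-4-vinylcyclopent-2-en-1-one
Conditions: MnO2, CH2Cl2, rt
Reagents that add atoms: none
Why: Chemoselective manganese dioxide oxidation of the secondary allylic alcohol; the tertiary alcohol cannot be oxidised, and no chromium oxidant is used so allylic transposition is avoided and the carbinol centre is retained.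

Step 10
Reactants: 16 (R)-4-hydroxy-4-vinylcyclopent-2-en-1-one
Product: 18 triethyl{[(3R)-3-(triethylsilyloxy)-3-vinylcyclopenta-1,4-dien-1-yl]oxy}silane, via mono-silyl ether 17 (not isolated)
Conditions: Et3SiOTf (2.4 equiv), Et3N, CH2Cl2, −78 → 0 °C; used directly
Reagents that add atoms: triethylsilyl trifluoromethanesulfonate, CC[Si](CC)(CC)OS(=O)(=O)C(F)(F)F
Why: Silyl triflate/amine silylation of the tertiary alcohol followed by soft enolisation toward the only alpha-CH2 gives the cross-conjugated 2-silyloxydiene, which cannot tautomerise because its sp3 carbon is quaternary.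

Step 11
Reactants: 11 [8-(tert-butyldimethylsilyloxy)-4-methoxy-5,6,7,8-tetrahydronaphthalen-1-yl](2-chloronaphtho[1,8-de][1,3]dioxin-2-yl)methanone; 18 triethyl{[(3R)-3-(triethylsilyloxy)-3-vinylcyclopenta-1,4-dien-1-yl]oxy}silane
Product: 19 (4R,5S)-5-{2-[8-(tert-butyldimethylsilyloxy)-4-methoxy-5,6,7,8-tetrahydronaphthalene-1-carbonyl]naphtho[1,8-de][1,3]dioxin-2-yl}-4-(triethylsilyloxy)-4-vinylcyclopent-2-en-1-one
Conditions: AgOTf, 2,6-di-tert-butyl-4-methylpyridine, 4 Å MS, CH2Cl2, −78 → −30 °C; aq NaHCO3
Reagents that add atoms: none
Why: Silver-promoted ionisation of the alpha-chloro ketal (Koenigs–Knorr-type activation of an alpha-halo ether) should give a dioxocarbenium ion without beta-hydrogens that alkylates the silyl dienol ether at its nucleophilic terminus in a Mukaiyama-type SN1 alkylation, as in C-glycosylation and tert-alkylation of enol silanes; approach anti to the bulky C4 silyloxy group places the new substituent cis to vinyl and sets C5 as S.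

Step 12
Reactants: 19 (4R,5S)-5-{2-[8-(tert-butyldimethylsilyloxy)-4-methoxy-5,6,7,8-tetrahydronaphthalene-1-carbonyl]naphtho[1,8-de][1,3]dioxin-2-yl}-4-(triethylsilyloxy)-4-vinylcyclopent-2-en-1-one
Product: 20 (4R,5S)-4-hydroxy-5-{2-[8-hydroxy-4-methoxy-5,6,7,8-tetrahydronaphthalene-1-carbonyl]naphtho[1,8-de][1,3]dioxin-2-yl}-4-vinylcyclopent-2-en-1-one
Conditions: HF·pyridine, pyridine, THF, 0 °C → rt
Reagents that add atoms: none
Why: Buffered fluoride desilylation frees both alcohols without generating an alkoxide, so the beta-hydroxy ketone is not exposed to retro-aldol cleavage and both stereocentres are kept.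

Step 13
Reactants: 20 (4R,5S)-4-hydroxy-5-{2-[8-hydroxy-4-methoxy-5,6,7,8-tetrahydronaphthalene-1-carbonyl]naphtho[1,8-de][1,3]dioxin-2-yl}-4-vinylcyclopent-2-en-1-one
Product: 24 9-methoxy-2,3-dihydro-1H-phenalene analogue of spiropreussione B (1-deoxo-2,3-dihydro methyl ether), via lactol 21 (not isolated), via isobenzofuran 22 (not isolated), via oxa-bridged cycloadduct 23 (not isolated)
Conditions: (+)-camphor-10-sulfonic acid (0.3 equiv), degassed PhMe (0.005 M), 80 °C, argon
Reagents that add atoms: none
Why: Acid closes the hydroxy ketone to lactol 21 and ionises it to an oxocarbenium ion that loses the tetralin C1 proton to give isobenzofuran 22, whose two furan carbons add suprafacially across the vinyl group in an intramolecular Diels–Alder reaction; the acid then opens the oxygen bridge of 23 and two eliminations of water aromatise ring B. The closest known chemistry is in-situ isobenzofuran formation from 2-acylbenzyl alcohols or their lactol ethers, capture by a tethered unactivated alkene, and acid-promoted dehydrative aromatisation of the 1,4-epoxy adduct. The indane ring closes as the five-membered ring defined by the three-atom tether (ketal carbon, C5 and C4 of the cyclopentenone) and ring B closes as the six-membered ring of the [4+2] addition, forming C5–C6 and C3a–C4. No stereocentre is created, since the bridge centres of 23 vanish on aromatisation and the cis ring fusion is already fixed by the (4R,5S) centres, only the cis vinyl/ketal arrangement being able to reach the furan. The tether dictates which furan carbon meets which alkene carbon and excludes the ring enone (it would have to build a norbornane cage), high dilution suppresses addition to the enone of a second molecule, and the weak sulfonic acid at 80 °C should spare the tertiary allylic alcohol and the diaryl ketal.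

Step 14
Reactants: 24 9-methoxy-2,3-dihydro-1H-phenalene analogue of spiropreussione B
Product: 26 spiropreussione B methyl ether (9-methoxy-1H-phenalen-1-one core), via dihydrophenalenone 25 (not isolated)
Conditions: DDQ (3.3 equiv), 1,4-dioxane/H2O (10:1), rt → 60 °C
Reagents that add atoms: water, O
Why: DDQ benzylic oxidation by hydride abstraction should start at the CH2 on C9a, whose cation is stabilised by the ortho methoxy group far better than the cation at the other benzylic CH2; water capture and further oxidation give the aryl ketone, which DDQ then dehydrogenates to the fully conjugated phenalenone.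

Step 15
Reactants: 26 spiropreussione B methyl ether
Product: 27 spiropreussione B
Conditions: MgI2·OEt2, PhMe/Et2O, 50 °C; 1 M HCl
Reagents that add atoms: none
Why: Chelation-assisted O-demethylation of a methoxy group peri to a ketone (here a vinylogous ester) by MgI2, in which iodide removes the methyl group by SN2 attack; the conditions are non-basic, so the beta-hydroxy ketone and both stereocentres should survive.

Compound list
1 | 5-methoxy-1-tetralone | COc1cccc2C(=O)CCCc12 | starting material
2 | 5-methoxy-1,2,3,4-tetrahydronaphthalen-1-ol (racemic) | COc1cccc2C(O)CCCc12 | intermediate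
3 | tert-butyl[(5-methoxy-1,2,3,4-tetrahydronaphthalen-1-yl)oxy]dimethylsilane (racemic) | COc1cccc2C(O[Si](C)(C)C(C)(C)C)CCCc12 | intermediate
4 | [(8-bromo-5-methoxy-1,2,3,4-tetrahydronaphthalen-1-yl)oxy](tert-butyl)dimethylsilane (racemic) | COc1ccc(Br)c2C(O[Si](C)(C)C(C)(C)C)CCCc12 | intermediate
5 | naphthalene-1,8-diol | Oc1cccc2cccc(O)c12 | starting material
6 | ethyl dibromoacetate | CCOC(=O)C(Br)Br | starting material
7 | ethyl naphtho[1,8-de][1,3]dioxine-2-carboxylate | CCOC(=O)C1Oc2cccc3cccc(O1)c23 | intermediate
8 | [8-(tert-butyldimethylsilyloxy)-4-methoxy-5,6,7,8-tetrahydronaphthalen-1-yl]lithium (racemic) | COc1ccc([Li])c2C(O[Si](C)(C)C(C)(C)C)CCCc12 | intermediate (not isolated)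
9 | [8-(tert-butyldimethylsilyloxy)-4-methoxy-5,6,7,8-tetrahydronaphthalen-1-yl](naphtho[1,8-de][1,3]dioxin-2-yl)methanone (racemic) | COc1ccc(C(=O)C3Oc4cccc5cccc(O3)c45)c2C(O[Si](C)(C)C(C)(C)C)CCCc12 | intermediate
10 | lithium enolate of 9 (O-lithio ketene acetal) | COc1ccc(C(O[Li])=C3Oc4cccc5cccc(O3)c45)c2C(O[Si](C)(C)C(C)(C)C)CCCc12 | intermediate (not isolated)
11 | [8-(tert-butyldimethylsilyloxy)-4-methoxy-5,6,7,8-tetrahydronaphthalen-1-yl](2-chloronaphtho[1,8-de][1,3]dioxin-2-yl)methanone (racemic) | COc1ccc(C(=O)C3(Cl)Oc4cccc5cccc(O3)c45)c2C(O[Si](C)(C)C(C)(C)C)CCCc12 | intermediate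
12 | (R)-4-(tert-butyldimethylsilyloxy)cyclopent-2-en-1-one | O=C1C=C[C@H](O[Si](C)(C)C(C)(C)C)C1 | starting material
13 | vinylmagnesium bromide | C=C[Mg]Br | starting material
14 | (1R,4R)-4-(tert-butyldimethylsilyloxy)-1-vinylcyclopent-2-en-1-ol (vinyl trans to the silyl ether) | O[C@]1(C=C)C=C[C@H](O[Si](C)(C)C(C)(C)C)C1 | intermediate
15 | (1R,4R)-1-vinylcyclopent-2-ene-1,4-diol (cis-diol) | O[C@]1(C=C)C=C[C@H](O)C1 | intermediate
16 | (R)-4-hydroxy-4-vinylcyclopent-2-en-1-one | O=C1C=C[C@](O)(C=C)C1 | intermediate
17 | (R)-4-(triethylsilyloxy)-4-vinylcyclopent-2-en-1-one | O=C1C=C[C@](O[Si](CC)(CC)CC)(C=C)C1 | intermediate (not isolated)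
18 | triethyl{[(3R)-3-(triethylsilyloxy)-3-vinylcyclopenta-1,4-dien-1-yl]oxy}silane | C=C[C@@]1(O[Si](CC)(CC)CC)C=CC(O[Si](CC)(CC)CC)=C1 | intermediate
19 | (4R,5S)-5-{2-[8-(tert-butyldimethylsilyloxy)-4-methoxy-5,6,7,8-tetrahydronaphthalene-1-carbonyl]naphtho[1,8-de][1,3]dioxin-2-yl}-4-(triethylsilyloxy)-4-vinylcyclopent-2-en-1-one (both epimers at the tetralin carbinol carbon) | COc1ccc(C(=O)C3(Oc4cccc5cccc(O3)c45)[C@@H]6C(=O)C=C[C@]6(O[Si](CC)(CC)CC)C=C)c2C(O[Si](C)(C)C(C)(C)C)CCCc12 | intermediate
20 | (4R,5S)-4-hydroxy-5-{2-[8-hydroxy-4-methoxy-5,6,7,8-tetrahydronaphthalene-1-carbonyl]naphtho[1,8-de][1,3]dioxin-2-yl}-4-vinylcyclopent-2-en-1-one (tetralol aryl ketone, both carbinol epimers) | COc1ccc(C(=O)C3(Oc4cccc5cccc(O3)c45)[C@@H]6C(=O)C=C[C@]6(O)C=C)c2C(O)CCCc12 | intermediate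
21 | lactol of 20: the tetralin C1 oxygen is bonded to the former ketone carbon, which carries OH, aryl C8 and the ketal carbon | COc1ccc2c3c1CCCC3OC2(O)C4(Oc5cccc6cccc(O4)c56)[C@@H]7C(=O)C=C[C@]7(O)C=C | intermediate (not isolated)
22 | isobenzofuran from 21 by loss of water; furan carbons are tetralin C1 and the former ketone carbon | COC1=C2CCCC3=C2C(C=C1)=C(O3)C4(Oc5cccc6cccc(O4)c56)[C@@H]7C(=O)C=C[C@]7(O)C=C | intermediate (not isolated)
23 | oxygen-bridged (1,4-epoxy) cycloadduct: furan carbons bonded to the former vinyl CH2 and CH, side chain syn to the bridge, transient bridge centres left open in the SMILES | COc1ccc2c3c1CCCC3(O4)CC5C24C6(Oc7cccc8cccc(O6)c78)[C@@H]9C(=O)C=C[C@@]95O | intermediate (not isolated)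
24 | 9-methoxy-2,3-dihydro-1H-phenalene fused at C5–C6 to the indane ring; C6 on the spiro ketal carbon, C5 on the tertiary carbinol (R), cis-fused cyclopentenone with ring-fusion CH (S) | COc1ccc2c3c1CCCc3cc4c2C5(Oc6cccc7cccc(O5)c67)[C@@H]8C(=O)C=C[C@]48O | intermediate
25 | 9-methoxy-2,3-dihydro-1H-phenalen-1-one analogue of 24 (ketone on the carbon attached to C9a) | COc1ccc2c3c1C(=O)CCc3cc4c2C5(Oc6cccc7cccc(O5)c67)[C@@H]8C(=O)C=C[C@]48O | intermediate (not isolated)
26 | spiropreussione B methyl ether (9-methoxy-1H-phenalen-1-one core) | COc1ccc2c3c1C(=O)C=Cc3cc4c2C5(Oc6cccc7cccc(O5)c67)[C@@H]8C(=O)C=C[C@]48O | intermediate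
27 | spiropreussione B | Oc1ccc2c3c1C(=O)C=Cc3cc4c2C5(Oc6cccc7cccc(O5)c67)[C@@H]8C(=O)C=C[C@]48O | target

Total step count: 15. Longest linear sequence: 10 steps (1, 2, 3, 5, 6, 11, 12, 13, 14, 15).

Steps most likely to fail

Step 13. The cascade may be diverted by E1 dehydration of the benzylic alcohol before the lactol ionises, by addition of the isobenzofuran to the enone of a second molecule, or by incomplete opening of the oxygen bridge. The fallback stages the cascade and leaves from 20. Methanol, trimethyl orthoformate and pyridinium tosylate at rt should convert 20 into the lactol methyl ether F1, the classical isobenzofuran precursor. Catalytic acetic acid in refluxing dilute toluene should eliminate methanol to 22 and deliver cycloadduct 23, which is isolated this time. A separate short exposure to methanesulfonic acid in CH2Cl2 at −20 → 0 °C should then aromatise 23, rejoining the route at 24.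

Step 11. Ionisation of the chloride may be slow, the cation may be captured by the neighbouring silyl ether oxygen or by triflate, or the diene may be attacked on the wrong face (a C5 epimer would be removed by chromatography, since only the cis vinyl/ketal isomer can cyclise in step 13). The fallback replaces the cationic bond formation by a radical one and leaves from 9. Enolate 10 is quenched with N-bromosuccinimide to give the alpha-bromo ketone F2. Visible-light photoredox reduction of F2 (Ir(ppy)3, blue light, 2,6-lutidine, MeCN) should generate the alpha-keto radical, which adds to the terminus of silyl dienol ether 18; oxidation and loss of the silyl group give the 1,4-diketone, rejoining the route at 19.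

Step 14. Regiocontrol may be lost if the first benzylic cation eliminates to a phenalene instead of being trapped by water, because further oxidation would give a methoxyphenalenium ion that hydrolyses at the methoxy-bearing carbon. The fallback leaves from 24 and uses 2-iodoxybenzoic acid in DMSO at 65–80 °C. This oxidises the electron-richest benzylic CH2 to the ketone by electron transfer with oxygen delivered from iodine, so 25 is isolated. More of the same reagent then dehydrogenates the ketone to the enone, rejoining the route at 26; no new compound is made.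

Further compounds
F1 | step 13 | lactol methyl ether of 20 (cyclic methyl ketal: the tetralin C1 oxygen and OMe on the former ketone carbon) | COc1ccc2c3c1CCCC3OC2(OC)C4(Oc5cccc6cccc(O4)c56)[C@@H]7C(=O)C=C[C@]7(O)C=C
F2 | step 11 | [8-(tert-butyldimethylsilyloxy)-4-methoxy-5,6,7,8-tetrahydronaphthalen-1-yl](2-bromonaphtho[1,8-de][1,3]dioxin-2-yl)methanone (racemic) | COc1ccc(C(=O)C3(Br)Oc4cccc5cccc(O3)c45)c2C(O[Si](C)(C)C(C)(C)C)CCCc12
F0 | step 14 | none | none
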